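Readings and results were computed for substances that don't exist; the scatter is artificial.

A closed, stirred vessel at constant temperature holds the substrate and what it turns into, and I follow each species as a fraction of the charge.

| setting | theta | epsilon | flask |
|---|---|---|---|
| substrate | 0.0050 M | 0.0075 M | 0.010 M |
| remark | run made earlier | run made earlier |  |
| time |  |  | 6.0 h |

| run | time / h | isomer of the product A / % | target / % |
|---|---|---|---|
| theta | 0.833 | 12 | 0 |
| theta | 1.50 | 18 | 5 |
| theta | 2.50 | 27 | 7 |
| theta | 3.00 | 37 | 10 |
| theta | 4.00 | 40 | 10 |
| theta | 5.00 | 43 | 9 |
| epsilon | 0.333 | 1 | 3 |
| epsilon | 1.00 | 14 | 2 |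
| epsilon | 1.50 | 20 | 7 |
| epsilon | 2.50 | 29 | 7 |
| epsilon | 4.00 | 38 | 7 |
| epsilon | 5.00 | 45 | 8 |

(standard deviation of a reading: 2 percentage points)

- ratio of isomer of the product A to target at 6.0 min
- ratio of isomer of the product A to target at 50 min
- ratio of isomer of the product A to target at 6.0 h
- which of isomer of the product A and target there is more of at 6.0 h

- the numbers in the tables scatter by 2 percentage points (one standard deviation)

Does the size of the charge matter? The epsilon run starts with 1.50 times the charge of the theta run, yet at 5.00 h their fractions of isomer of the product A differ by 2 percentage points. That is less than the 2.8 points by which a difference of two readings scatters. So I treat the fractions as independent of the charge, as first-order steps would make them, and carry them to the flask.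

Who leads, then? Summing both runs at 5.00 h gives 5.18: this is the lead ratio, isomer of the product A over target in fractions of the charge. The small target sum, 17.0 %, makes it uncertain by about 0.861.

Can the last 60.0 min overturn it? Averaged over the runs, from 2.50 h to 5.00 h isomer of the product A gains 16 points, while target gains 1.5 points, far less. So I commit to isomer of the product A leading in the flask at 6.0 h, with a ratio near 5.18. The ratios at 6.0 min and 50 min I leave open: the earliest readings, from the epsilon run at 0.333 h, are 1 % of isomer of the product A and 3 % of target, a gap smaller than the scatter of a difference.

For 6.0 min, 50 min and 6.0 h the forecast gives ratios of 3, 3.8 and 5.8, with isomer of the product A ahead, and says “the kinetics look first order”.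

At those times the flask gives ratios of 0.655, 4.14 and 4.39, with 47.6 % of isomer of the product A against 10.8 % of target at 6.0 h.

    target ⇌ isomer of the product A (K = 3.78, k = 0.00537 min⁻¹)
    isomer of the product A ⇌ isomer of the product B (K = 0.323, k = 0.00128 min⁻¹)
    substrate ⇌ target (K = 2.30, k = 0.00134 min⁻¹)
    isomer of the product B ⇌ substrate (k = 0.0252 min⁻¹)

The neighbouring flask takes 0.040 M of substrate, 4.00 times the charge of the first flask, with the time held. Treating the fractions as independent of the charge, I carry the lead ratio read from the runs, 5.18, to the neighbouring flask too, and expect isomer of the product A to lead there. The neighbouring flask gives 4.39 at 6.0 h, with 47.6 % of isomer of the product A and 11.0 % of substrate left.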